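## Structural features

The target is an achiral, hexabrominated diaryl ether in which a phenol ring (ring A) and a hydroquinone ring (ring B) are joined by one oxygen between C4 of ring A and C1' of ring B. Ring A carries OH on C1, bromine on C2, C5 and C6, and its only hydrogen on C3. Ring B is fully substituted, with the aryloxy group on C1', hydroxyls on C2' and C5', and bromine on C3', C4' and C6'. There is no stereocentre, so no relation between neighbouring stereocentres has to be controlled. The fragile parts are the hydroquinone of ring B (easily oxidised to the quinone), the 4-aryloxyphenol of ring A (cleavable at C4 by oxidants) and the six C–Br bonds (intolerant of organolithium reagents and low-valent metals), so bromine is best introduced last. The real difficulty is twofold: the ether oxygen is flanked by C2'–OH and C6'–Br on one side and C5–Br on the other, which makes a late coupling of brominated halves unattractive, and ring A must take up exactly three bromine atoms while C3 stays free. The key step exploits the 1,2,4-trioxygenation of ring B: C5' with its oxygen maps onto an alkoxycarbene carbon, C2' onto a carbonyl ligand, C1' and C6' onto an aryloxyacetylene, and C3' and C4' onto a vinyl group, so ring B is built around an ether oxygen that is already attached.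

## Logic of the disconnections

**18 to 16 (through 17).** The six C–Br bonds at C2, C5 and C6 of ring A and at C3', C4' and C6' of ring B are cut together. Each of these carbons is ortho to an oxygen substituent, and C3 and C5 of ring A are equivalent until one of them has reacted, so the position that must stay free needs control of the amount of electrophile only, not of regiochemistry. The gain is that 16 carries no halogen and can be reached with organolithium and metal carbonyl chemistry. The forward step must stop at three substitutions on ring A, and must accept that ring B passes through the quinone level of 17 and is returned by a reductive work-up.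

**16 to 15.** Two O–CH3 bonds and one O–Si bond are cut. These caps are what the ring synthesis delivers (silyl on the C2' oxygen, methyl on the C5' oxygen) or what the lithium chemistry of the alkyne partner requires (methyl on the C1 oxygen). The skeleton is not simplified, but 15 is stable to air where 16 is not. The forward step needs one reagent that removes all three caps and leaves the diaryl ether alone.

**15 to 5 and 12 (through 13 and 14).** The bonds C5'–C6', C1'–C2' and C2'–C3' are cut, so ring B falls into a three-carbon carbene ligand (C3', C4', C5'), one carbonyl ligand (C2') and a two-carbon alkyne (C1', C6'). The cut is made here because the oxygen pattern of ring B is that of a benzannulation product, and because the ether oxygen then enters on an sp carbon and no aryl–oxygen bond has to be forged. One ring, three skeletal bonds and the placement of three oxygen atoms are gained in one step. The forward step needs a single orientation of the alkyne and a silyl migration to oxygen that outruns hydrogen migration.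

**5 to 1 and 2 (through 3 and 4).** The bond between the carbene carbon and the vinyl carbon and the O–CH3 bond are cut, the standard way back from an alkoxycarbene complex to an organolithium, a metal carbonyl and a methylating agent. The gain is two commercial materials. The forward step must keep the E geometry of the vinyl group through halogen–lithium exchange.

**12 to 9 (through 10 and 11).** The triple bond is traced back to a 1,2-dichloroalkene, with two C–Cl bonds and one C–H bond restored on paper. A terminal aryloxyacetylene is too labile to store, whereas 9 can be purified and kept. The forward step needs two equivalents of a strong base and a cold, non-acidic quench.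

**9 to 6 and 7 (through 8).** The O–C(sp2) bond is cut, leaving a phenol and a chlorinated two-carbon electrophile, both bulk chemicals. The forward step must add the phenoxide once only, which the elimination–addition path through 8 provides.

## Other disconnections considered

**Alternative 1:** The cut is the O–C4 ether bond together with the C5–Br bond of ring A, with every other bromine already in place. In the forward step fluoride unmasks the C4–C5 aryne from 3,5-dibromo-4-methoxy-2-(trimethylsilyl)phenyl trifluoromethanesulfonate A2. The phenoxide of 3,4,6-tribromo-2,5-dimethoxyphenol A3 adds at C4, and the C5 anion takes bromine from a polybromomethane. The product is the trimethyl ether A1, one demethylation away from 18.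
- In favour: the plan is convergent and joins two crowded halves without a metal catalyst. The place of every bromine is decided before the coupling, so C3 never meets electrophilic bromine. The inductive pull of the C6 bromine gives a rational basis for attack at C4.
- Against: A3 is a doubly ortho-substituted, electron-poor and therefore sluggish nucleophile. The aryl anion must find the bromine donor before any proton source. A2 and A3 each need a multistep, regiocontrolled synthesis in which C–Br bonds must survive the installation of the silyl and triflate groups.
- Comparison: on the placing of bromine and on convergency this alternative is better than the chosen plan, which depends on stopping at three substitutions on ring A. On step economy the chosen plan should be shorter, since its two partners come from commercial materials in one and two steps. Mechanistically both key steps are extensions of known reaction classes to demanding partners, so they are roughly equal in risk.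

**Alternative 2:** The cut is the C2'–O bond of ring B, traced back to a carbon–carbonyl bond so that the ether and the future C5 substituent are held in a tricyclic template. In the forward step 2,6-dimethoxyxanthone A5 undergoes Baeyer–Villiger oxidation with a strong peracid. The ring B carbon (para to methoxy, ortho to the ring oxygen) should migrate to give 2,7-dimethoxydibenzo[b,e][1,4]dioxepin-11-one A4. Lactone hydrolysis would then free the C2' hydroxyl and leave a carboxyl group on C5 for later decarboxylative bromination.
- In favour: A5 is open to classical xanthone chemistry, and the ether is made early and unhindered. The C2' oxygen is placed by migratory aptitude. The carboxyl marks C5, the one ring A position that substitution reaches with difficulty; on that point this alternative is better than the chosen plan.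
- Against: the xanthone carbonyl is vinylogous to the ring oxygen and a poor electrophile, while both anisole rings invite hydroxylation by the peracid. After ring opening, five brominations, a bromodecarboxylation at a doubly ortho-substituted acid and a demethylation remain.
- Comparison: both plans place the oxygens of ring B by construction and not by coupling, so they are equal there. This alternative is longer by several operations, and its key oxidation rests on a less well-supported substrate class than the benzannulation.

**Alternative 3:** The cut is C4–C5 and C1–C6 of ring A, which is assembled from a furan (C1 to C4 with the C1 oxygen) and an alkyne (C5, C6). In the forward step 2-(2,5-dimethoxyphenoxy)furan A7 and methyl 3-bromopropiolate A8 combine in a Diels–Alder reaction. The oxygen bridge opens at the ketal-like bridgehead C4 and the ring aromatises to methyl 2-bromo-6-(2,5-dimethoxyphenoxy)-3-hydroxybenzoate A6.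
- In favour: ring A arrives with C1–OH, C4–O-aryl, C6–Br and an ester marker on C5, with C2 and C3 still hydrogen. C2 is then ortho to the free phenol and C3 is not, so the three-of-four problem of ring A is solved by construction; here this alternative is better than the chosen plan. The polarisation of both partners supports the required orientation.
- Against: 2-aryloxyfurans are acid-sensitive and easily oxidised, and making A7 itself needs an awkward oxygen–furan bond. A8 is an unstable, lachrymatory dienophile. The ester must be exchanged for bromine by hydrolysis and decarboxylative bromination between two ortho substituents, and ring B still needs three brominations and two demethylations.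
- Comparison: both plans build a ring from a heteroatom-substituted π-component and so attach the ether oxygen before the ring is crowded, which makes them equal in concept. This alternative is inferior in step count and in the stability of its precursors. The chosen plan builds ring B, whose full substitution leaves no regiochemical question in the bromination.

Key step: step 4

Assumption: the trimethylsilyl ether 15 is taken into step 5 without chromatography on silica, since partial loss of the silyl group leads to the same product 16.

## Route

Step 1
Reactants: 1 (E)-(2-bromovinyl)trimethylsilane; 2 chromium hexacarbonyl Cr(CO)6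
Product: 5 pentacarbonyl[(E)-1-methoxy-3-(trimethylsilyl)prop-2-en-1-ylidene]chromium, via (E)-2-(trimethylsilyl)vinyllithium 3 (not isolated), via lithium acylpentacarbonylchromate 4 (not isolated)
Conditions: t-BuLi (2.0 equiv), Et2O, −78 °C; Cr(CO)6, −78 → 0 °C; Me3OBF4, CH2Cl2, 0 °C
Reagents that add atoms: trimethyloxonium tetrafluoroborate, C[O+](C)C.F[B-](F)(F)F
Why: Bromine–lithium exchange on a vinyl bromide proceeds with retention of the E geometry, the vinyllithium adds to a carbonyl ligand of Cr(CO)6, and O-methylation of the acylmetalate completes the classical alkoxycarbene complex synthesis. The β-silyl group should keep the vinylcarbene complex from conjugate addition and polymerisation.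

Step 2
Reactants: 6 4-methoxyphenol; 7 trichloroethylene
Product: 9 (E)-1-[(1,2-dichloroethenyl)oxy]-4-methoxybenzene, via dichloroacetylene 8 (not isolated)
Conditions: K2CO3 (1.5 equiv), DMF, 70 °C
Reagents that add atoms: none
Why: Base-induced dehydrochlorination of 7 gives 8 only transiently, and anti addition of the phenoxide followed by protonation should give the E dichlorovinyl ether (elimination–addition vinylation of a phenol). The carbonate base avoids a metal hydride, and 8 never accumulates.

Step 3
Reactants: 9 (E)-1-[(1,2-dichloroethenyl)oxy]-4-methoxybenzene
Product: 12 1-(ethynyloxy)-4-methoxybenzene, via 1-[(chloroethynyl)oxy]-4-methoxybenzene 10 (not isolated), via lithium (4-methoxyphenoxy)acetylide 11 (not isolated)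
Conditions: n-BuLi (2.2 equiv), Et2O, −78 → −40 °C; MeOH, −78 °C; cold pH 7 wash, solution used at once
Reagents that add atoms: none
Why: The first equivalent of base dehydrochlorinates 9 to the chloroalkyne 10, the second exchanges chlorine for lithium at the sp carbon, and a cold neutral proton source releases the terminal ynol ether (dehydrohalogenation with halogen–lithium exchange). 12 is kept cold and in solution because aryloxyacetylenes hydrate and polymerise when concentrated.

Step 4
Reactants: 5 pentacarbonyl[(E)-1-methoxy-3-(trimethylsilyl)prop-2-en-1-ylidene]chromium; 12 1-(ethynyloxy)-4-methoxybenzene
Product: 15 [4-methoxy-2-(4-methoxyphenoxy)phenoxy]trimethylsilane, via chromium-bound silylcyclohexadienone 13 (not isolated), via arene tricarbonylchromium complex 14 (not isolated)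
Conditions: THF (degassed, 0.05 M), 12 (1.5 equiv) added slowly, 50 °C, Ar; then air, hexane–Et2O, rt; filtration through Celite
Reagents that add atoms: none
Why: Thermal loss of one CO from the zerovalent chromium complex 5 frees a site for 12, which inserts into the chromium–carbene bond with its CH terminus bonding to the carbene carbon (C5'–C6'). Migratory insertion of a CO ligand at the new carbene carbon (C1'–C2') gives a chromium-bound dienylketene, and ring B closes by a 6π electrocyclisation that forms C2'–C3' and gives the dienone 13. A 1,3 shift of silicon from C3' to the carbonyl oxygen aromatises the ring to the arene complex 14 with the C2' oxygen silylated, and air then removes the Cr(CO)3 fragment to give 15. The closest known reaction type is the Dötz benzannulation of β-silylvinyl alkoxycarbene complexes of chromium with terminal alkynes, of which heteroatom-substituted alkynes are less usual partners. No stereocentre remains, since the sp3 carbon C3' of 13 is transient and is erased by the silyl shift. The step needs one orientation of the alkyne; the size difference of its two ends and the polarisation of the ynol ether (nucleophilic CH terminus, electrophilic carbene carbon) both place the aryloxy carbon next to the CO-derived C2'. It also needs benzannulation to outrun cyclobutenone formation, double alkyne uptake and decay of 12, which a coordinating solvent, dilution and slow addition of 12 are meant to secure.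

Step 5
Reactants: 15 [4-methoxy-2-(4-methoxyphenoxy)phenoxy]trimethylsilane
Product: 16 2-(4-hydroxyphenoxy)benzene-1,4-diol
Conditions: BBr3 (4 equiv), CH2Cl2, −78 °C → rt; degassed H2O, 0 °C, Ar
Reagents that add atoms: none
Why: Lewis acid cleavage of aryl methyl ethers by BBr3 removes both methyl groups, and the same reagent and the aqueous work-up remove the silyl group, while the diaryl ether is inert. Work-up under argon limits air oxidation of the hydroquinone.

Step 6
Reactants: 16 2-(4-hydroxyphenoxy)benzene-1,4-diol
Product: 18 2,3,5-tribromo-6-(2,3,5-tribromo-4-hydroxyphenoxy)benzene-1,4-diol, via hexabromoquinone 17 (not isolated)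
Conditions: Br2 (6.0 equiv), AcOH, 20 °C; Br2 (1.05 equiv), 50 °C; then aq Na2S2O4, EtOAc, rt
Reagents that add atoms: bromine, BrBr
Why: Electrophilic aromatic bromination should first take C2 and C6 (ortho to the ring A phenol) and C3', C4' and C6' of the hydroquinone; one further equivalent is consumed in oxidising ring B to the quinone, so seven equivalents are needed, not six. The last, slower substitution falls on C5, which is equivalent to C3 until it reacts, so the regiochemistry cannot go wrong, and the added bromine and the crowding between C2–Br and the aryloxy group should retard a fourth substitution. Dithionite reduces 17 to the hydroquinone and destroys residual bromine.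

## Compound list

1 | (E)-(2-bromovinyl)trimethylsilane | C[Si](C)(C)/C=C/Br | starting material
2 | chromium hexacarbonyl Cr(CO)6 | O=C=[Cr](=C=O)(=C=O)(=C=O)(=C=O)=C=O | starting material
3 | (E)-2-(trimethylsilyl)vinyllithium | [Li]/C=C/[Si](C)(C)C | intermediate
4 | lithium pentacarbonyl[(E)-1-oxido-3-(trimethylsilyl)prop-2-en-1-ylidene]chromate | [Li+].[O-]C(/C=C/[Si](C)(C)C)=[Cr](=C=O)(=C=O)(=C=O)(=C=O)=C=O | intermediate
5 | pentacarbonyl[(E)-1-methoxy-3-(trimethylsilyl)prop-2-en-1-ylidene]chromium | COC(/C=C/[Si](C)(C)C)=[Cr](=C=O)(=C=O)(=C=O)(=C=O)=C=O | intermediate
6 | 4-methoxyphenol | COc1ccc(O)cc1 | starting material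
7 | trichloroethylene | ClC=C(Cl)Cl | starting material
8 | dichloroacetylene | ClC#CCl | intermediate
9 | (E)-1-[(1,2-dichloroethenyl)oxy]-4-methoxybenzene | Cl/C=C(/Cl)Oc1ccc(OC)cc1 | intermediate
10 | 1-[(chloroethynyl)oxy]-4-methoxybenzene | ClC#COc1ccc(OC)cc1 | intermediate
11 | lithium (4-methoxyphenoxy)acetylide | [Li]C#COc1ccc(OC)cc1 | intermediate
12 | 1-(ethynyloxy)-4-methoxybenzene | C#COc1ccc(OC)cc1 | intermediate
13 | tricarbonylchromium-bound 4-methoxy-2-(4-methoxyphenoxy)-6-(trimethylsilyl)cyclohexa-2,4-dien-1-one (racemic at C6, transient) | COC1=CC([Si](C)(C)C)C(=O)C(Oc2ccc(OC)cc2)=C1.O=C=[Cr](=C=O)=C=O | intermediate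
14 | tricarbonyl{η6-[4-methoxy-2-(4-methoxyphenoxy)phenoxy]trimethylsilane}chromium | COc1ccc(Oc2cc(OC)ccc2O[Si](C)(C)C)cc1.O=C=[Cr](=C=O)=C=O | intermediate
15 | [4-methoxy-2-(4-methoxyphenoxy)phenoxy]trimethylsilane | COc1ccc(Oc2cc(OC)ccc2O[Si](C)(C)C)cc1 | intermediate
16 | 2-(4-hydroxyphenoxy)benzene-1,4-diol | Oc1ccc(Oc2cc(O)ccc2O)cc1 | intermediate
17 | 2,3,5-tribromo-6-(2,3,5-tribromo-4-hydroxyphenoxy)cyclohexa-2,5-diene-1,4-dione | O=C1C(Oc2cc(Br)c(O)c(Br)c2Br)=C(Br)C(=O)C(Br)=C1Br | intermediate
18 | 2,3,5-tribromo-6-(2,3,5-tribromo-4-hydroxyphenoxy)benzene-1,4-diol | Oc1c(Br)cc(Oc2c(O)c(Br)c(Br)c(O)c2Br)c(Br)c1Br | target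

## Step count and least certain steps

Total step count: 6. Longest linear sequence: 5 steps (6 → 9 → 12 → 15 → 16 → 18); step 1 supplies the second partner for step 4.

**Step 4 (key step).** The electron-rich ynol ether may be diverted before the ring closes. Possible diversions are insertion without CO uptake, cyclobutenone formation from the ketene intermediate, uptake of a second alkyne, and thermal decay of the alkyne at 50 °C before it meets the coordinatively unsaturated chromium. A hydrogen shift instead of the silyl shift would be harmless, because a silyl group left on C3' would be replaced by bromine in step 6.
Fallback: the benzannulation is given up and the ether is made by coupling while ring B is still unhindered. From 6, an Ullmann coupling with 2-bromo-1,4-dimethoxybenzene F1 (CuI, N,N-dimethylglycine, Cs2CO3, dioxane, 90 °C) should give 1,4-dimethoxy-2-(4-methoxyphenoxy)benzene F2. BBr3 in CH2Cl2 then removes the three methyl groups and the route is rejoined at 16.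

**Step 6.** Three processes threaten this step:
- over-substitution at C3 of ring A if the last equivalent of bromine is not consumed selectively;
- stalling at five bromine atoms, because ring B at the quinone level withdraws the ether oxygen's lone pair from ring A;
- oxidative attack at C4 (para to the ring A phenol) or displacement of the aryloxy group from the quinone by bromide, either of which would break the ether.

Fallback: the easy and the difficult substitutions are separated and all oxidisable hydroxyls are capped. From 16, six equivalents of Br2 in AcOH at 20 °C followed by Na2S2O4 should give 2,3,5-tribromo-6-(3,5-dibromo-4-hydroxyphenoxy)benzene-1,4-diol F3. Acetylation (Ac2O, pyridine) gives 2-(4-acetoxy-3,5-dibromophenoxy)-3,5,6-tribromo-1,4-phenylene diacetate F4, in which neither a phenol nor a hydroquinone is left to be oxidised. One equivalent of Br2 with FeBr3 in CH2Cl2 then substitutes one of the two equivalent ring A positions ortho to the ether oxygen to give 2-(4-acetoxy-2,3,5-tribromophenoxy)-3,5,6-tribromo-1,4-phenylene diacetate F5. Acid methanolysis (HCl, MeOH, 50 °C) returns the route at 18.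

**Step 3.** The terminal aryloxyacetylene may be lost during isolation, by hydration to the aryl acetate with traces of acid or by polymerisation on concentration. Ortho-lithiation of the anisole ring by excess base is a minor concern at low temperature.
Fallback: the alkyne is stored in a capped form. From 9, the same lithiation is run, but 11 is quenched with Me3SiCl to give [(4-methoxyphenoxy)ethynyl]trimethylsilane F6, which can be purified and kept cold. Tetrabutylammonium fluoride in wet THF at −20 °C releases 12 directly into the solution used for step 4, so the route is rejoined at 12.

## Further compounds

F1 | step 4 | 2-bromo-1,4-dimethoxybenzene | COc1ccc(OC)c(Br)c1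
F2 | step 4 | 1,4-dimethoxy-2-(4-methoxyphenoxy)benzene | COc1ccc(Oc2cc(OC)ccc2OC)cc1
F3 | step 6 | 2,3,5-tribromo-6-(3,5-dibromo-4-hydroxyphenoxy)benzene-1,4-diol | Oc1c(Br)cc(Oc2c(O)c(Br)c(Br)c(O)c2Br)cc1Br
F4 | step 6 | 2-(4-acetoxy-3,5-dibromophenoxy)-3,5,6-tribromo-1,4-phenylene diacetate | CC(=O)Oc1c(Br)cc(Oc2c(OC(C)=O)c(Br)c(Br)c(OC(C)=O)c2Br)cc1Br
F5 | step 6 | 2-(4-acetoxy-2,3,5-tribromophenoxy)-3,5,6-tribromo-1,4-phenylene diacetate | CC(=O)Oc1c(Br)cc(Oc2c(OC(C)=O)c(Br)c(Br)c(OC(C)=O)c2Br)c(Br)c1Br
F6 | step 3 | [(4-methoxyphenoxy)ethynyl]trimethylsilane | COc1ccc(OC#C[Si](C)(C)C)cc1
A1 | alternative 1 | 1,2,4-tribromo-3,6-dimethoxy-5-(2,3,5-tribromo-4-methoxyphenoxy)benzene (trimethyl ether of the target) | COc1c(Br)cc(Oc2c(OC)c(Br)c(Br)c(OC)c2Br)c(Br)c1Br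
A2 | alternative 1 | 3,5-dibromo-4-methoxy-2-(trimethylsilyl)phenyl trifluoromethanesulfonate | COc1c(Br)cc(OS(=O)(=O)C(F)(F)F)c([Si](C)(C)C)c1Br
A3 | alternative 1 | 3,4,6-tribromo-2,5-dimethoxyphenol | Oc1c(OC)c(Br)c(Br)c(OC)c1Br
A4 | alternative 2 | 2,7-dimethoxydibenzo[b,e][1,4]dioxepin-11-one | COc1ccc2Oc3cc(OC)ccc3OC(=O)c2c1
A5 | alternative 2 | 2,6-dimethoxyxanthen-9-one | COc1ccc2oc3cc(OC)ccc3c(=O)c2c1
A6 | alternative 3 | methyl 2-bromo-6-(2,5-dimethoxyphenoxy)-3-hydroxybenzoate | Oc1ccc(Oc2cc(OC)ccc2OC)c(C(=O)OC)c1Br
A7 | alternative 3 | 2-(2,5-dimethoxyphenoxy)furan | COc1ccc(OC)c(Oc2ccco2)c1
A8 | alternative 3 | methyl 3-bromopropiolate | COC(=O)C#CBr
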